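## Retrosynthetic overview

1. The target is a ten-membered carbocycle (ring A, C1–C10) fused at C6/C7 to a butenolide (ring B, O–C6–C7=C11–C12). The plan rests on one feature of ring A: the saturated C2–C3 bridge ends at C4 of the Z-trisubstituted C4=C5 olefin. Ring A is therefore opened at C3–C4 into a C2=C3 vinyl group and a Z-configured C4 alkenyl iodide, and is closed last by hydroboration and B-alkyl Suzuki–Miyaura coupling.
2. Ring B is formed first, by an intramolecular Horner–Wadsworth–Emmons reaction of the C6 ester of α-hydroxy ketone 27 with phosphonoacid 23 (C11–C13).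
3. The C8–C9 bond comes from a syn boron aldol reaction of ketone 19 (C4–C8; C6 from (S)-glycerate, Z iodide from a Stork–Zhao olefination) with aldehyde 7 (C1–C3, C9, C10; Evans aldol with acrolein).
4. The silyl groups are graded, TES (O6) before TBS (O1, O13) before TIPS (O9), with PMB on O8, so that O6, O8, O1/O13 and O9 are released in that order for lactone, tiglate, acetate/ketone and free alcohol.

Key step: step 21

Remark: atoms carry germacranolide numbers (C1 ketone carbon, C2–C3 CH2CH2, C4=C5 with the C15 methyl on C4, C6 lactone O–CH, C7=C11, C8 O-tigloyl, C9 OH, C10 with the C14 methyl, C12 lactone C=O, C13 CH2OAc); TBS = tert-butyldimethylsilyl, TES = triethylsilyl, TIPS = triisopropylsilyl, PMB = 4-methoxybenzyl (TBSO etc. = the corresponding oxy groups); 9, 11 and 20 are assumed to be purchasable.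

## Route

Step 1
Reactants: 1 (R)-4-benzyl-3-propionyloxazolidin-2-one; 2 acrolein
Product: 4 (R)-4-benzyl-3-[(2R,3S)-3-hydroxy-2-methylpent-4-enoyl]oxazolidin-2-one, via dibutylboron Z-enolate 3 (not isolated)
Conditions: Bu2BOTf, Et3N, CH2Cl2, −78 → 0 °C; 2, −78 → 0 °C; H2O2, MeOH, pH 7 buffer
Reagents that add atoms: none
Why: Evans syn aldol reaction: the Z enolborinate reacts through a Zimmerman–Traxler chair on the face away from the benzyl group, which sets C10 and C1 as the 2R,3S syn pair.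

Step 2
Reactants: 4 (R)-4-benzyl-3-[(2R,3S)-3-hydroxy-2-methylpent-4-enoyl]oxazolidin-2-one
Product: 5 (2R,3S)-3-hydroxy-N-methoxy-N,2-dimethylpent-4-enamide
Conditions: MeNH(OMe)·HCl, AlMe3, THF, −20 → 0 °C
Reagents that add atoms: N,O-dimethylhydroxylamine hydrochloride CNOC.Cl
Why: AlMe3-mediated transamidation to the Weinreb amide, assisted by the free β-hydroxyl, removes the auxiliary without touching C10.

Step 3
Reactants: 5 (2R,3S)-3-hydroxy-N-methoxy-N,2-dimethylpent-4-enamide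
Product: 6 (2R,3S)-3-(TBSO)-N-methoxy-N,2-dimethylpent-4-enamide
Conditions: TBSOTf, 2,6-lutidine, CH2Cl2, −78 → 0 °C
Reagents that add atoms: tert-butyldimethylsilyl triflate CC(C)(C)[Si](C)(C)OS(=O)(=O)C(F)(F)F
Why: Silylation of the secondary allylic alcohol; TBS on O1 is chosen to outlast the TES cleavage at O6 and to fall before the TIPS group on O9.

Step 4
Reactants: 6 (2R,3S)-3-(TBSO)-N-methoxy-N,2-dimethylpent-4-enamide
Product: 7 (2R,3S)-3-(TBSO)-2-methylpent-4-enal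
Conditions: iBu2AlH, THF, −78 °C
Reagents that add atoms: none
Why: Hydride reduction of a Weinreb amide stops at the chelated tetrahedral intermediate, so the aldehyde is released only on work-up and C10 is not epimerised.

Step 5
Reactants: 8 4-methoxybenzyl alcohol; 9 tributyl(iodomethyl)stannane
Product: 10 tributyl{[(4-methoxybenzyl)oxy]methyl}stannane
Conditions: NaH, THF/DMF, 0 °C → rt
Reagents that add atoms: none
Why: Williamson etherification (SN2 at the iodomethyl carbon) gives the stannane that serves as the PMBOCH2 carbanion source for C8.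

Step 6
Reactants: 11 methyl (S)-2,2-dimethyl-1,3-dioxolane-4-carboxylate
Product: 12 (S)-2,2-dimethyl-1,3-dioxolane-4-carbaldehyde
Conditions: iBu2AlH, CH2Cl2, −78 °C
Reagents that add atoms: none
Why: Low-temperature partial reduction of the ester gives the aldehyde (future C5) and leaves the dioxolane stereocentre (future C6) untouched.

Step 7
Reactants: 12 (S)-2,2-dimethyl-1,3-dioxolane-4-carbaldehyde
Product: 13 (R)-4-[(Z)-2-iodoprop-1-en-1-yl]-2,2-dimethyl-1,3-dioxolane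
Conditions: EtPPh3I, n-BuLi, THF, 0 °C; I2, −78 °C; NaN(SiMe3)2, −20 °C; 12, −78 → −20 °C
Reagents that add atoms: ethyltriphenylphosphonium iodide CC[P+](c1ccccc1)(c1ccccc1)c1ccccc1.[I-]; iodine II
Why: Stork–Zhao olefination: the α-iodo ylide reacts under kinetic Wittig control to place iodine cis to the dioxolane carbon, which fixes the Z geometry of C4=C5.

Step 8
Reactants: 13 (R)-4-[(Z)-2-iodoprop-1-en-1-yl]-2,2-dimethyl-1,3-dioxolane
Product: 14 (2R,3Z)-4-iodopent-3-ene-1,2-diol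
Conditions: AcOH/H2O (4:1), 40 °C
Reagents that add atoms: none
Why: Acid hydrolysis of the acetonide; the electron-poor iodoalkene disfavours allylic ionisation at C6.

Step 9
Reactants: 14 (2R,3Z)-4-iodopent-3-ene-1,2-diol
Product: 15 (2R,3Z)-4-iodo-1,2-bis(TESO)pent-3-ene
Conditions: TESCl, imidazole, DMAP (cat.), CH2Cl2, 0 °C → rt
Reagents that add atoms: chlorotriethylsilane CC[Si](Cl)(CC)CC
Why: Exhaustive silylation; TES on O6 is the most labile silyl group of the route and the primary TES ether is the handle for the next step.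

Step 10
Reactants: 15 (2R,3Z)-4-iodo-1,2-bis(TESO)pent-3-ene
Product: 16 (2R,3Z)-4-iodo-2-(TESO)pent-3-enal
Conditions: (COCl)2, DMSO, CH2Cl2, −78 → −35 °C; Et3N, −78 → 0 °C
Reagents that add atoms: none
Why: Under Swern conditions a primary TES ether is converted directly into the aldehyde while the more hindered secondary TES ether survives, and the cold amine step protects the C6 stereocentre.

Step 11
Reactants: 16 (2R,3Z)-4-iodo-2-(TESO)pent-3-enal; 10 tributyl{[(4-methoxybenzyl)oxy]methyl}stannane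
Product: 18 (3R,4Z)-5-iodo-1-(PMBO)-3-(TESO)hex-4-en-2-ol (both C2 epimers), via [(4-methoxybenzyl)oxy]methyllithium 17 (not isolated)
Conditions: 10, n-BuLi, THF, −78 °C; 16, −78 °C; AcOH quench at −78 °C
Reagents that add atoms: none
Why: Tin–lithium exchange gives the α-alkoxymethyllithium, which adds to the aldehyde faster than it exchanges with the alkenyl iodide; the new C7 carbinol centre is oxidised in the next step, and the cold acidic quench suppresses silyl migration.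

Step 12
Reactants: 18 (3R,4Z)-5-iodo-1-(PMBO)-3-(TESO)hex-4-en-2-ol
Product: 19 (3R,4Z)-5-iodo-1-(PMBO)-3-(TESO)hex-4-en-2-one
Conditions: Dess–Martin periodinane, pyridine, CH2Cl2, 0 °C → rt
Reagents that add atoms: none
Why: Buffered Dess–Martin oxidation gives the C7 ketone under non-enolising conditions, so C6 is preserved.

Step 13
Reactants: 20 benzyl 2-(diethoxyphosphoryl)acetate
Product: 21 benzyl 2-(diethoxyphosphoryl)-3-hydroxypropanoate (racemic)
Conditions: (CH2O)n, piperidine (cat.), THF, 60 °C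
Reagents that add atoms: formaldehyde (as paraformaldehyde) C=O
Why: Amine-catalysed aldol-type hydroxymethylation of the phosphonoacetate installs C13; limiting the formaldehyde stops the reaction before a second equivalent can undergo olefination.

Step 14
Reactants: 21 benzyl 2-(diethoxyphosphoryl)-3-hydroxypropanoate
Product: 22 benzyl 3-(TBSO)-2-(diethoxyphosphoryl)propanoate (racemic)
Conditions: TBSCl, imidazole, DMF, 0 °C → rt
Reagents that add atoms: tert-butylchlorodimethylsilane CC(C)(C)[Si](C)(C)Cl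
Why: Silylation of the primary alcohol blocks retro-addition and gives the O13 protecting group, which does not ionise under palladium catalysis as an acetate would.

Step 15
Reactants: 22 benzyl 3-(TBSO)-2-(diethoxyphosphoryl)propanoate
Product: 23 3-(TBSO)-2-(diethoxyphosphoryl)propanoic acid (racemic)
Conditions: H2 (1 atm), Pd/C (cat.), EtOAc, rt
Reagents that add atoms: none
Why: Hydrogenolysis frees the acid without base, so the β-silyloxy phosphonate cannot undergo elimination.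

Step 16
Reactants: 19 (3R,4Z)-5-iodo-1-(PMBO)-3-(TESO)hex-4-en-2-one; 7 (2R,3S)-3-(TBSO)-2-methylpent-4-enal
Product: 25 (3S,4S,5R,6S,8R,9Z)-3-(TBSO)-5-hydroxy-10-iodo-6-(PMBO)-4-methyl-8-(TESO)undeca-1,9-dien-7-one, via dibutylboron Z-enolate 24 (not isolated)
Conditions: Bu2BOTf, iPr2NEt, CH2Cl2, −78 °C; 7, −78 → −20 °C; H2O2, MeOH, pH 7 buffer, 0 °C
Reagents that add atoms: none
Why: Syn boron aldol reaction: enolisation on the less hindered CH2OPMB side gives the Z enolborinate, whose chair transition state sets the 8,9-syn pair; the C6 silyloxy centre directs attack (dipole-minimised arrangement of α′-silyloxy Z enolates) to the 6,8-syn product, and this coincides with the anti-Felkin preference of Z enolates for α-methyl aldehydes, so C8 and C9 arise in a matched reaction.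

Step 17
Reactants: 25 (3S,4S,5R,6S,8R,9Z)-3-(TBSO)-5-hydroxy-10-iodo-6-(PMBO)-4-methyl-8-(TESO)undeca-1,9-dien-7-one
Product: 26 (3S,4R,5R,6S,8R,9Z)-3-(TBSO)-10-iodo-6-(PMBO)-4-methyl-8-(TESO)-5-(TIPSO)undeca-1,9-dien-7-one
Conditions: TIPSOTf, 2,6-lutidine, CH2Cl2, −78 → 0 °C
Reagents that add atoms: triisopropylsilyl triflate CC(C)[Si](OS(=O)(=O)C(F)(F)F)(C(C)C)C(C)C
Why: The silyl triflate protects the hindered β-hydroxy ketone alcohol (O9) faster than it enolises the ketone; TIPS is the silyl group that must survive to the last step.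

Step 18
Reactants: 26 (3S,4R,5R,6S,8R,9Z)-3-(TBSO)-10-iodo-6-(PMBO)-4-methyl-8-(TESO)-5-(TIPSO)undeca-1,9-dien-7-one
Product: 27 (3S,4R,5R,6S,8R,9Z)-3-(TBSO)-8-hydroxy-10-iodo-6-(PMBO)-4-methyl-5-(TIPSO)undeca-1,9-dien-7-one
Conditions: HF·pyridine, pyridine, THF, 0 °C
Reagents that add atoms: none
Why: Buffered fluoride cleaves the TES ether selectively in the presence of the secondary TBS and TIPS ethers and frees O6 under conditions that do not enolise the α-hydroxy ketone.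

Step 19
Reactants: 27 (3S,4R,5R,6S,8R,9Z)-3-(TBSO)-8-hydroxy-10-iodo-6-(PMBO)-4-methyl-5-(TIPSO)undeca-1,9-dien-7-one; 23 3-(TBSO)-2-(diethoxyphosphoryl)propanoic acid
Product: 28 O6 ester of 27 with 23 (both epimers at the phosphonate carbon)
Conditions: DCC, DMAP (cat.), CH2Cl2, 0 °C → rt
Reagents that add atoms: none
Why: Steglich esterification acylates the only free hydroxyl (O6) with retention at C6; the stereocentre at the phosphonate carbon is destroyed in the next step.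

Step 20
Reactants: 28 O6 ester of 27 with 23
Product: 29 (5R)-3-[(TBSO)methyl]-4-[(1R,2R,3R,4S)-4-(TBSO)-1-(PMBO)-3-methyl-2-(TIPSO)hex-5-en-1-yl]-5-[(Z)-2-iodoprop-1-en-1-yl]furan-2(5H)-one
Conditions: LiCl, iPr2NEt, MeCN, 0 °C → rt
Reagents that add atoms: none
Why: Intramolecular Horner–Wadsworth–Emmons reaction: the lithium-chelated phosphonate is deprotonated by the weak amine base and adds to the neighbouring C7 ketone in a five-membered closure, giving the C7=C11 butenolide (ring B) with the CH2OTBS group on C11.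

Step 21
Reactants: 29 (5R)-3-[(TBSO)methyl]-4-[(1R,2R,3R,4S)-4-(TBSO)-1-(PMBO)-3-methyl-2-(TIPSO)hex-5-en-1-yl]-5-[(Z)-2-iodoprop-1-en-1-yl]furan-2(5H)-one
Product: 31 (1S,6R,8R,9R,10R)-1,13-bis(TBSO)-8-(PMBO)-9-(TIPSO)germacra-4Z,7(11)-dien-12,6-olide, via B-alkyl-9-BBN 30 (not isolated)
Conditions: 9-BBN, THF, 0 °C → rt; then syringe-pump addition to PdCl2(dppf) (cat.), AsPh3, K3PO4 (aq), DMF/THF, 45 °C, about 1 mM
Reagents that add atoms: none
Why: 9-BBN adds anti-Markovnikov to the only monosubstituted alkene (C2=C3) and places boron on C3, while the trisubstituted iodoalkene, the tetrasubstituted butenolide olefin and the lactone carbonyl are too hindered or too electron-poor to react. Zerovalent palladium then inserts into the C4–I bond with retention of the Z geometry, the base turns the alkylborane into a borate that transfers the primary C3 alkyl group to the divalent alkenylpalladium, and reductive elimination forms C3–C4; this is an intramolecular B-alkyl Suzuki–Miyaura macrocyclisation, a known reaction type. Ring A (ten-membered) closes by intramolecular sp3–sp2 coupling at C3–C4, helped by the butenolide already in place, which holds C5–C6–C7–C8 and so brings C3 and C4 closer. No stereocentre is created; the olefin geometry was fixed in step 7 and both palladium steps are stereoretentive. The step needs cyclisation to beat oligomerisation, protodeboronation and β-hydride elimination, for which slow addition at high dilution, the wide-bite-angle dppf ligand and AsPh3 are chosen, and it needs a base that spares the C6 proton and the lactone, for which aqueous K3PO4 is chosen.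

Step 22
Reactants: 31 (1S,6R,8R,9R,10R)-1,13-bis(TBSO)-8-(PMBO)-9-(TIPSO)germacra-4Z,7(11)-dien-12,6-olide
Product: 32 (1S,6R,8R,9R,10R)-1,13-bis(TBSO)-8-hydroxy-9-(TIPSO)germacra-4Z,7(11)-dien-12,6-olide
Conditions: DDQ, CH2Cl2/pH 7 buffer, 0 °C
Reagents that add atoms: none
Why: Oxidative cleavage of the PMB ether (hydride abstraction from the electron-rich benzylic position, then hydrolysis) frees O8 alone; silyl ethers and the olefins are inert under the buffered conditions.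

Step 23
Reactants: 32 (1S,6R,8R,9R,10R)-1,13-bis(TBSO)-8-hydroxy-9-(TIPSO)germacra-4Z,7(11)-dien-12,6-olide
Product: 33 (1S,6R,8R,9R,10R)-1,13-bis(TBSO)-8-(tigloyloxy)-9-(TIPSO)germacra-4Z,7(11)-dien-12,6-olide
Conditions: tigloyl chloride, pyridine, DMAP (cat.), CH2Cl2, 0 °C → rt
Reagents that add atoms: (E)-2-methylbut-2-enoyl chloride C/C=C(\C)C(=O)Cl
Why: DMAP-catalysed acylation of the only free hydroxyl installs the tiglate (the thermodynamically preferred E ester) before the base-sensitive β-oxy ketone exists.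

Step 24
Reactants: 33 (1S,6R,8R,9R,10R)-1,13-bis(TBSO)-8-(tigloyloxy)-9-(TIPSO)germacra-4Z,7(11)-dien-12,6-olide
Product: 34 (1S,6R,8R,9R,10R)-1,13-dihydroxy-8-(tigloyloxy)-9-(TIPSO)germacra-4Z,7(11)-dien-12,6-olide
Conditions: HF·pyridine, pyridine, THF, 0 °C → rt
Reagents that add atoms: none
Why: Fluoride removes the primary allylic and the unhindered secondary TBS ethers, while the hindered secondary TIPS ether on O9 is much slower and stays.

Step 25
Reactants: 34 (1S,6R,8R,9R,10R)-1,13-dihydroxy-8-(tigloyloxy)-9-(TIPSO)germacra-4Z,7(11)-dien-12,6-olide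
Product: 35 (1S,6R,8R,9R,10R)-13-acetoxy-1-hydroxy-8-(tigloyloxy)-9-(TIPSO)germacra-4Z,7(11)-dien-12,6-olide
Conditions: Ac2O, 2,4,6-collidine, CH2Cl2, −20 °C
Reagents that add atoms: acetic anhydride CC(=O)OC(C)=O
Why: Acetylation with a hindered weak base at low temperature discriminates the primary C13 hydroxyl from the secondary C1 hydroxyl.

Step 26
Reactants: 35 (1S,6R,8R,9R,10R)-13-acetoxy-1-hydroxy-8-(tigloyloxy)-9-(TIPSO)germacra-4Z,7(11)-dien-12,6-olide
Product: 36 (6R,8R,9R,10S)-13-acetoxy-1-oxo-8-(tigloyloxy)-9-(TIPSO)germacra-4Z,7(11)-dien-12,6-olide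
Conditions: Dess–Martin periodinane, pyridine, CH2Cl2, 0 °C → rt
Reagents that add atoms: none
Why: Dess–Martin oxidation of the only free alcohol gives the C1 ketone under conditions too mild to epimerise C10 or eliminate the β-silyloxy group; the C1 configuration carried from step 1 is erased here.

Step 27
Reactants: 36 (6R,8R,9R,10S)-13-acetoxy-1-oxo-8-(tigloyloxy)-9-(TIPSO)germacra-4Z,7(11)-dien-12,6-olide
Product: 37 (6R,8R,9R,10S)-13-acetoxy-9-hydroxy-1-oxo-8-(tigloyloxy)germacra-4Z,7(11)-dien-12,6-olide (target)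
Conditions: HF·pyridine (excess), THF, rt
Reagents that add atoms: none
Why: Acidic fluoride cleaves the last silyl ether; acidic conditions are chosen over basic fluoride so that the tiglate does not migrate from O8 to O9 and the β-hydroxy ketone does not undergo retro-aldol cleavage or elimination.

## Compound list

1 | (R)-4-benzyl-3-propionyloxazolidin-2-one | CCC(=O)N1[C@H](Cc2ccccc2)COC1=O | starting material
2 | acrolein | C=CC=O | starting material
3 | dibutylboron (Z)-enolate of 1 | C/C=C(\OB(CCCC)CCCC)N1[C@H](Cc2ccccc2)COC1=O | intermediate (not isolated)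
4 | (R)-4-benzyl-3-[(2R,3S)-3-hydroxy-2-methylpent-4-enoyl]oxazolidin-2-one | C=C[C@H](O)[C@@H](C)C(=O)N1[C@H](Cc2ccccc2)COC1=O | intermediate
5 | (2R,3S)-3-hydroxy-N-methoxy-N,2-dimethylpent-4-enamide | C=C[C@H](O)[C@@H](C)C(=O)N(C)OC | intermediate
6 | (2R,3S)-3-[(tert-butyldimethylsilyl)oxy]-N-methoxy-N,2-dimethylpent-4-enamide | C=C[C@H](O[Si](C)(C)C(C)(C)C)[C@@H](C)C(=O)N(C)OC | intermediate
7 | (2R,3S)-3-[(tert-butyldimethylsilyl)oxy]-2-methylpent-4-enal | C=C[C@H](O[Si](C)(C)C(C)(C)C)[C@@H](C)C=O | intermediate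
8 | 4-methoxybenzyl alcohol | COc1ccc(CO)cc1 | starting material
9 | tributyl(iodomethyl)stannane | CCCC[Sn](CI)(CCCC)CCCC | starting material
10 | tributyl{[(4-methoxybenzyl)oxy]methyl}stannane | CCCC[Sn](CCCC)(CCCC)COCc1ccc(OC)cc1 | intermediate
11 | methyl (S)-2,2-dimethyl-1,3-dioxolane-4-carboxylate | COC(=O)[C@@H]1COC(C)(C)O1 | starting material
12 | (S)-2,2-dimethyl-1,3-dioxolane-4-carbaldehyde | O=C[C@@H]1COC(C)(C)O1 | intermediate
13 | (R)-4-[(Z)-2-iodoprop-1-en-1-yl]-2,2-dimethyl-1,3-dioxolane | C/C(I)=C/[C@@H]1COC(C)(C)O1 | intermediate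
14 | (2R,3Z)-4-iodopent-3-ene-1,2-diol | C/C(I)=C/[C@@H](O)CO | intermediate
15 | (2R,3Z)-4-iodo-1,2-bis[(triethylsilyl)oxy]pent-3-ene | C/C(I)=C/[C@@H](O[Si](CC)(CC)CC)CO[Si](CC)(CC)CC | intermediate
16 | (2R,3Z)-4-iodo-2-[(triethylsilyl)oxy]pent-3-enal | C/C(I)=C/[C@@H](O[Si](CC)(CC)CC)C=O | intermediate
17 | [(4-methoxybenzyl)oxy]methyllithium | [Li]COCc1ccc(OC)cc1 | intermediate (not isolated)
18 | (3R,4Z)-5-iodo-1-[(4-methoxybenzyl)oxy]-3-[(triethylsilyl)oxy]hex-4-en-2-ol, both C2 epimers | C/C(I)=C/[C@@H](O[Si](CC)(CC)CC)C(O)COCc1ccc(OC)cc1 | intermediate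
19 | (3R,4Z)-5-iodo-1-[(4-methoxybenzyl)oxy]-3-[(triethylsilyl)oxy]hex-4-en-2-one | C/C(I)=C/[C@@H](O[Si](CC)(CC)CC)C(=O)COCc1ccc(OC)cc1 | intermediate
20 | benzyl 2-(diethoxyphosphoryl)acetate | CCOP(=O)(CC(=O)OCc1ccccc1)OCC | starting material
21 | benzyl 2-(diethoxyphosphoryl)-3-hydroxypropanoate, racemic | CCOP(=O)(OCC)C(CO)C(=O)OCc1ccccc1 | intermediate
22 | benzyl 3-[(tert-butyldimethylsilyl)oxy]-2-(diethoxyphosphoryl)propanoate, racemic | CCOP(=O)(OCC)C(CO[Si](C)(C)C(C)(C)C)C(=O)OCc1ccccc1 | intermediate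
23 | 3-[(tert-butyldimethylsilyl)oxy]-2-(diethoxyphosphoryl)propanoic acid, racemic | CCOP(=O)(OCC)C(CO[Si](C)(C)C(C)(C)C)C(=O)O | intermediate
24 | dibutylboron (Z)-enolate of 19 (O–B and OPMB cis) | C/C(I)=C/[C@@H](O[Si](CC)(CC)CC)/C(OB(CCCC)CCCC)=C/OCc1ccc(OC)cc1 | intermediate (not isolated)
25 | (3S,4S,5R,6S,8R,9Z)-3-[(tert-butyldimethylsilyl)oxy]-5-hydroxy-10-iodo-6-[(4-methoxybenzyl)oxy]-4-methyl-8-[(triethylsilyl)oxy]undeca-1,9-dien-7-one | C/C(I)=C/[C@@H](O[Si](CC)(CC)CC)C(=O)[C@@H](OCc1ccc(OC)cc1)[C@H](O)[C@H](C)[C@@H](O[Si](C)(C)C(C)(C)C)C=C | intermediate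
26 | (3S,4R,5R,6S,8R,9Z)-3-[(tert-butyldimethylsilyl)oxy]-10-iodo-6-[(4-methoxybenzyl)oxy]-4-methyl-8-[(triethylsilyl)oxy]-5-[(triisopropylsilyl)oxy]undeca-1,9-dien-7-one | C/C(I)=C/[C@@H](O[Si](CC)(CC)CC)C(=O)[C@@H](OCc1ccc(OC)cc1)[C@H](O[Si](C(C)C)(C(C)C)C(C)C)[C@H](C)[C@@H](O[Si](C)(C)C(C)(C)C)C=C | intermediate
27 | (3S,4R,5R,6S,8R,9Z)-3-[(tert-butyldimethylsilyl)oxy]-8-hydroxy-10-iodo-6-[(4-methoxybenzyl)oxy]-4-methyl-5-[(triisopropylsilyl)oxy]undeca-1,9-dien-7-one | C/C(I)=C/[C@@H](O)C(=O)[C@@H](OCc1ccc(OC)cc1)[C@H](O[Si](C(C)C)(C(C)C)C(C)C)[C@H](C)[C@@H](O[Si](C)(C)C(C)(C)C)C=C | intermediate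
28 | (3S,4R,5R,6S,8R,9Z)-3-[(tert-butyldimethylsilyl)oxy]-10-iodo-6-[(4-methoxybenzyl)oxy]-4-methyl-7-oxo-5-[(triisopropylsilyl)oxy]undeca-1,9-dien-8-yl 3-[(tert-butyldimethylsilyl)oxy]-2-(diethoxyphosphoryl)propanoate, both epimers at the phosphonate carbon | C/C(I)=C/[C@@H](OC(=O)C(CO[Si](C)(C)C(C)(C)C)P(=O)(OCC)OCC)C(=O)[C@@H](OCc1ccc(OC)cc1)[C@H](O[Si](C(C)C)(C(C)C)C(C)C)[C@H](C)[C@@H](O[Si](C)(C)C(C)(C)C)C=C | intermediate
29 | (5R)-3-{[(tert-butyldimethylsilyl)oxy]methyl}-4-{(1R,2R,3R,4S)-4-[(tert-butyldimethylsilyl)oxy]-1-[(4-methoxybenzyl)oxy]-3-methyl-2-[(triisopropylsilyl)oxy]hex-5-en-1-yl}-5-[(Z)-2-iodoprop-1-en-1-yl]furan-2(5H)-one | C=C[C@H](O[Si](C)(C)C(C)(C)C)[C@@H](C)[C@@H](O[Si](C(C)C)(C(C)C)C(C)C)[C@H](OCc1ccc(OC)cc1)C2=C(CO[Si](C)(C)C(C)(C)C)C(=O)O[C@@H]2/C=C(/C)I | intermediate (key-step precursor)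
30 | B-alkyl-9-borabicyclo[3.3.1]nonane from 29, boron on C3 | B1(CC[C@H](O[Si](C)(C)C(C)(C)C)[C@@H](C)[C@@H](O[Si](C(C)C)(C(C)C)C(C)C)[C@H](OCc2ccc(OC)cc2)C3=C(CO[Si](C)(C)C(C)(C)C)C(=O)O[C@@H]3/C=C(/C)I)C4CCCC1CCC4 | intermediate (not isolated)
31 | (1S,6R,8R,9R,10R)-1,13-bis[(tert-butyldimethylsilyl)oxy]-8-[(4-methoxybenzyl)oxy]-9-[(triisopropylsilyl)oxy]germacra-4Z,7(11)-dien-12,6-olide | COc1ccc(CO[C@@H]2C3=C(CO[Si](C)(C)C(C)(C)C)C(=O)O[C@@H]3/C=C(/C)CC[C@H](O[Si](C)(C)C(C)(C)C)[C@@H](C)[C@H]2O[Si](C(C)C)(C(C)C)C(C)C)cc1 | intermediate (key-step product)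
32 | (1S,6R,8R,9R,10R)-1,13-bis[(tert-butyldimethylsilyl)oxy]-8-hydroxy-9-[(triisopropylsilyl)oxy]germacra-4Z,7(11)-dien-12,6-olide | O[C@@H]1C2=C(CO[Si](C)(C)C(C)(C)C)C(=O)O[C@@H]2/C=C(/C)CC[C@H](O[Si](C)(C)C(C)(C)C)[C@@H](C)[C@H]1O[Si](C(C)C)(C(C)C)C(C)C | intermediate
33 | (1S,6R,8R,9R,10R)-1,13-bis[(tert-butyldimethylsilyl)oxy]-8-(tigloyloxy)-9-[(triisopropylsilyl)oxy]germacra-4Z,7(11)-dien-12,6-olide | C/C=C(\C)C(=O)O[C@@H]1C2=C(CO[Si](C)(C)C(C)(C)C)C(=O)O[C@@H]2/C=C(/C)CC[C@H](O[Si](C)(C)C(C)(C)C)[C@@H](C)[C@H]1O[Si](C(C)C)(C(C)C)C(C)C | intermediate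
34 | (1S,6R,8R,9R,10R)-1,13-dihydroxy-8-(tigloyloxy)-9-[(triisopropylsilyl)oxy]germacra-4Z,7(11)-dien-12,6-olide | C/C=C(\C)C(=O)O[C@@H]1C2=C(CO)C(=O)O[C@@H]2/C=C(/C)CC[C@H](O)[C@@H](C)[C@H]1O[Si](C(C)C)(C(C)C)C(C)C | intermediate
35 | (1S,6R,8R,9R,10R)-13-acetoxy-1-hydroxy-8-(tigloyloxy)-9-[(triisopropylsilyl)oxy]germacra-4Z,7(11)-dien-12,6-olide | C/C=C(\C)C(=O)O[C@@H]1C2=C(COC(C)=O)C(=O)O[C@@H]2/C=C(/C)CC[C@H](O)[C@@H](C)[C@H]1O[Si](C(C)C)(C(C)C)C(C)C | intermediate
36 | (6R,8R,9R,10S)-13-acetoxy-1-oxo-8-(tigloyloxy)-9-[(triisopropylsilyl)oxy]germacra-4Z,7(11)-dien-12,6-olide | C/C=C(\C)C(=O)O[C@@H]1C2=C(COC(C)=O)C(=O)O[C@@H]2/C=C(/C)CCC(=O)[C@@H](C)[C@H]1O[Si](C(C)C)(C(C)C)C(C)C | intermediate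
37 | (6R,8R,9R,10S)-13-acetoxy-9-hydroxy-1-oxo-8-(tigloyloxy)germacra-4Z,7(11)-dien-12,6-olide (CNP0281168.1) | C/C=C(\C)C(=O)O[C@@H]1C2=C(COC(C)=O)C(=O)O[C@@H]2/C=C(/C)CCC(=O)[C@@H](C)[C@H]1O | target

## Step count and risks

Total step count: 27 (steps 1–27, three branches plus the main line).
Longest linear sequence: 19 steps (11 → 37 through steps 6–12 and 16–27).

Steps most likely to fail:

1. Step 21 (ring closure). Closing a ten-membered ring may be slower than protodeboronation of the borate, β-hydride elimination of the alkylpalladium or intermolecular coupling, and the aqueous base may epimerise C6 or open the lactone. Fallback, setting out from 29 and returning at 31: the same bond is closed without base by a Negishi coupling. Alkylborane 30 is oxidised in the flask (NaBO3·4H2O, THF/H2O) to the primary alcohol F1, which is turned into the primary iodide F2 (I2, PPh3, imidazole). Zinc dust with LiCl in THF inserts only into the sp3 C–I bond to give the alkylzinc iodide F3. Slow addition of F3 to Pd(PPh3)4 in THF at 40 °C gives 31.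

2. Step 16 (fragment aldol). The facial bias of the C6 silyloxy centre may oppose the anti-Felkin preference of aldehyde 7, giving poor facial selectivity, or enolisation may leak toward C6. Fallback, setting out from aldehyde 7 and returning at 28: the C6 epimer of the ketone is used, so that its bias is reversed, and C6 is inverted when the ester is made. Purchased (R)-2,2-dimethyl-1,3-dioxolane-4-carbaldehyde F4 is taken through the chemistry of steps 7–12 to the dioxolane F5, the diol F6, the bis-TES ether F7, the aldehyde F8, the carbinol F9 and the ketone F10. The aldol reaction of F10 with 7 under the conditions of step 16 gives the adduct F11, TIPS protection gives F12, and TES cleavage gives the hydroxy ketone F13. Mitsunobu esterification of F13 with acid 23 (PPh3, DIAD, toluene, 0 °C) proceeds with inversion at C6 and delivers 28.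

3. Step 20 (butenolide closure). The amine base may enolise the α-acyloxy ketone, or deprotonate the product at C6, and so epimerise C6; the phosphonate carbanion may also lose silyloxide by β-elimination before it reaches the ketone. Fallback, setting out from 27 and returning at 29: the C7–C11 bond is made without base by a Reformatsky reaction. DL-serine is diazotised (NaNO2, KBr, aqueous HBr) to 2-bromo-3-hydroxypropanoic acid F14, which is silylated (TBSCl, imidazole) to the bis-silyl compound F15; the silyl ester is cleaved (K2CO3, MeOH/H2O) to the acid F16. DCC coupling of F16 with 27 gives the bromo ester F17, activated zinc in THF gives the β-hydroxy lactone F18 by intramolecular addition to the C7 ketone, and SOCl2/pyridine at 0 °C dehydrates F18 to 29.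

## Further compounds

F1 | step 21 | (5R)-3-{[(tert-butyldimethylsilyl)oxy]methyl}-4-{(1R,2R,3R,4S)-4-[(tert-butyldimethylsilyl)oxy]-6-hydroxy-1-[(4-methoxybenzyl)oxy]-3-methyl-2-[(triisopropylsilyl)oxy]hexyl}-5-[(Z)-2-iodoprop-1-en-1-yl]furan-2(5H)-one | OCC[C@H](O[Si](C)(C)C(C)(C)C)[C@@H](C)[C@@H](O[Si](C(C)C)(C(C)C)C(C)C)[C@H](OCc1ccc(OC)cc1)C2=C(CO[Si](C)(C)C(C)(C)C)C(=O)O[C@@H]2/C=C(/C)I
F2 | step 21 | primary iodide corresponding to F1 (6-iodohexyl side chain) | ICC[C@H](O[Si](C)(C)C(C)(C)C)[C@@H](C)[C@@H](O[Si](C(C)C)(C(C)C)C(C)C)[C@H](OCc1ccc(OC)cc1)C2=C(CO[Si](C)(C)C(C)(C)C)C(=O)O[C@@H]2/C=C(/C)I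
F3 | step 21 | alkylzinc iodide from F2 (zinc on C3) | I[Zn]CC[C@H](O[Si](C)(C)C(C)(C)C)[C@@H](C)[C@@H](O[Si](C(C)C)(C(C)C)C(C)C)[C@H](OCc1ccc(OC)cc1)C2=C(CO[Si](C)(C)C(C)(C)C)C(=O)O[C@@H]2/C=C(/C)I
F4 | step 16 | (R)-2,2-dimethyl-1,3-dioxolane-4-carbaldehyde (purchased) | O=C[C@H]1COC(C)(C)O1
F5 | step 16 | (S)-4-[(Z)-2-iodoprop-1-en-1-yl]-2,2-dimethyl-1,3-dioxolane | C/C(I)=C/[C@H]1COC(C)(C)O1
F6 | step 16 | (2S,3Z)-4-iodopent-3-ene-1,2-diol | C/C(I)=C/[C@H](O)CO
F7 | step 16 | (2S,3Z)-4-iodo-1,2-bis[(triethylsilyl)oxy]pent-3-ene | C/C(I)=C/[C@H](O[Si](CC)(CC)CC)CO[Si](CC)(CC)CC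
F8 | step 16 | (2S,3Z)-4-iodo-2-[(triethylsilyl)oxy]pent-3-enal | C/C(I)=C/[C@H](O[Si](CC)(CC)CC)C=O
F9 | step 16 | (3S,4Z)-5-iodo-1-[(4-methoxybenzyl)oxy]-3-[(triethylsilyl)oxy]hex-4-en-2-ol, both C2 epimers | C/C(I)=C/[C@H](O[Si](CC)(CC)CC)C(O)COCc1ccc(OC)cc1
F10 | step 16 | (3S,4Z)-5-iodo-1-[(4-methoxybenzyl)oxy]-3-[(triethylsilyl)oxy]hex-4-en-2-one | C/C(I)=C/[C@H](O[Si](CC)(CC)CC)C(=O)COCc1ccc(OC)cc1
F11 | step 16 | (3S,4S,5R,6S,8S,9Z)-3-[(tert-butyldimethylsilyl)oxy]-5-hydroxy-10-iodo-6-[(4-methoxybenzyl)oxy]-4-methyl-8-[(triethylsilyl)oxy]undeca-1,9-dien-7-one | C/C(I)=C/[C@H](O[Si](CC)(CC)CC)C(=O)[C@@H](OCc1ccc(OC)cc1)[C@H](O)[C@H](C)[C@@H](O[Si](C)(C)C(C)(C)C)C=C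
F12 | step 16 | (3S,4R,5R,6S,8S,9Z)-3-[(tert-butyldimethylsilyl)oxy]-10-iodo-6-[(4-methoxybenzyl)oxy]-4-methyl-8-[(triethylsilyl)oxy]-5-[(triisopropylsilyl)oxy]undeca-1,9-dien-7-one | C/C(I)=C/[C@H](O[Si](CC)(CC)CC)C(=O)[C@@H](OCc1ccc(OC)cc1)[C@H](O[Si](C(C)C)(C(C)C)C(C)C)[C@H](C)[C@@H](O[Si](C)(C)C(C)(C)C)C=C
F13 | step 16 | (3S,4R,5R,6S,8S,9Z)-3-[(tert-butyldimethylsilyl)oxy]-8-hydroxy-10-iodo-6-[(4-methoxybenzyl)oxy]-4-methyl-5-[(triisopropylsilyl)oxy]undeca-1,9-dien-7-one | C/C(I)=C/[C@H](O)C(=O)[C@@H](OCc1ccc(OC)cc1)[C@H](O[Si](C(C)C)(C(C)C)C(C)C)[C@H](C)[C@@H](O[Si](C)(C)C(C)(C)C)C=C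
F14 | step 20 | 2-bromo-3-hydroxypropanoic acid, racemic | OCC(Br)C(=O)O
F15 | step 20 | tert-butyldimethylsilyl 2-bromo-3-[(tert-butyldimethylsilyl)oxy]propanoate, racemic | CC(C)(C)[Si](C)(C)OCC(Br)C(=O)O[Si](C)(C)C(C)(C)C
F16 | step 20 | 2-bromo-3-[(tert-butyldimethylsilyl)oxy]propanoic acid, racemic | CC(C)(C)[Si](C)(C)OCC(Br)C(=O)O
F17 | step 20 | O6 ester of 27 with F16 (both epimers at the bromo carbon) | C/C(I)=C/[C@@H](OC(=O)C(Br)CO[Si](C)(C)C(C)(C)C)C(=O)[C@@H](OCc1ccc(OC)cc1)[C@H](O[Si](C(C)C)(C(C)C)C(C)C)[C@H](C)[C@@H](O[Si](C)(C)C(C)(C)C)C=C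
F18 | step 20 | 7-hydroxy-7,11-dihydro analogue of 29 (β-hydroxy-γ-lactone, C7 and C11 as mixtures) | C=C[C@H](O[Si](C)(C)C(C)(C)C)[C@@H](C)[C@@H](O[Si](C(C)C)(C(C)C)C(C)C)[C@H](OCc1ccc(OC)cc1)C2(O)C(CO[Si](C)(C)C(C)(C)C)C(=O)O[C@@H]2/C=C(/C)I
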